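**Plan**
- Locants: C1 carries C7 (the CH2OBz carbon), C2 is the alkene CH, C3–C6 carry O3–O6, and the ring benzoate sits on O5.
- Retrosynthesis: cut the C–O bonds of a 3,4-carbonate mask, then the C3–O3 bond (back to a 1,6-epoxy-2-ene with a tert-butyl carbonate on O4), then the two oxirane C–O bonds, then the acyl–O bonds. The 1(6),2-diene goes back to shikimic acid by returning O3–H across C3/C6.
- Forward: the carbocycle comes intact from shikimic acid. O3 is removed by 1,4-dehydration, C7 is reduced and benzoylated, the oxirane ring (C1, C6, O) is closed, then the 1,3-dioxolan-2-one ring (C3, O3, CO, O4, C4) is closed and finally cleaved.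
- Enabling feature: in the target O3 is cis to O4 and 1,4-trans to O6 across C1=C2. This is what anti 1,4-opening of a C1–C6 oxirane next to a C2=C3 alkene by an oxygen tethered to O4 must leave.
- Stereochemistry: C4 and C5 come from shikimic acid, C6 (with C1 of the oxirane) from O5–H-directed epoxidation, C3 from the cis-fusing five-membered tether.

Key step: step 11

Remark: all intermediates keep the locants defined above; names and CIP descriptors refer to them.

Step 1
Reactants: 1 (−)-shikimic acid
Product: 3 methyl 3,4-O-isopropylideneshikimate [methyl (3R,4S,5R)-5-hydroxy-3,4-(isopropylidenedioxy)cyclohex-1-ene-1-carboxylate], via methyl shikimate 2 (not isolated)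
Conditions: MeOH, CSA (cat.), reflux; evaporate; Me2C(OMe)2, acetone, CSA (cat.), rt
Reagents that add atoms: methanol CO; 2,2-dimethoxypropane COC(C)(C)OC
Why: Fischer esterification followed by acid-catalysed transketalisation should place the ketal only across the cis-3,4-diol, because the trans-4,5-diol cannot span a dioxolane without strain, which leaves O5–H as the single free hydroxyl and touches no stereocentre.

Step 2
Reactants: 3 methyl 3,4-O-isopropylideneshikimate
Product: 4 methyl (3R,4R,5R)-5-[(tert-butyldiphenylsilyl)oxy]-3,4-(isopropylidenedioxy)cyclohex-1-ene-1-carboxylate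
Conditions: t-BuPh2SiCl, imidazole, DMAP (cat.), DMF, rt → 40 °C
Reagents that add atoms: tert-butyldiphenylsilyl chloride CC(C)(C)[Si](Cl)(c1ccccc1)c1ccccc1
Why: Imidazole-mediated silyl ether formation at the only free hydroxyl should leave the stereocentres alone, and this silyl group is chosen because it withstands the aqueous acid of step 3, screens O4 in steps 4 to 7 and leaves with fluoride in step 8.

Step 3
Reactants: 4 silyl ether acetonide
Product: 5 methyl (3R,4R,5R)-5-[(tert-butyldiphenylsilyl)oxy]-3,4-dihydroxycyclohex-1-ene-1-carboxylate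
Conditions: TFA–H2O (4:1), CH2Cl2, 0 °C
Reagents that add atoms: none
Why: Acid-catalysed ketal hydrolysis should free the cis-3,4-diol while the silyl ether and the methyl ester, both stable to cold aqueous TFA, stay in place.

Step 4
Reactants: 5 diol
Product: 8 methyl (4R,5R)-5-[(tert-butyldiphenylsilyl)oxy]-4-hydroxycyclohexa-1(6),2-diene-1-carboxylate, via allylic sulfenate 6 (not isolated), via tertiary sulfoxide 7 (not isolated)
Conditions: 2,4-(O2N)2C6H3SCl (1.05 equiv), Et3N, ClCH2CH2Cl, −20 °C → 60 °C
Reagents that add atoms: none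
Why: The sulfenyl chloride should esterify the unhindered allylic O3–H in preference to O4–H, which is crowded by the neighbouring silyl ether, after which a [2,3]-sigmatropic sulfenate-to-sulfoxide shift (Mislow–Evans rearrangement run in reverse) moves sulfur to C1 and the alkene to C2=C3, and thermal syn-elimination of the electron-poor aryl sulfoxide can take a hydrogen only from C6, so that this known 1,4-dehydration of allylic alcohols should give the 1(6),2-diene with C4 and C5 untouched.

Step 5
Reactants: 8 diene ester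
Product: 9 (4R,5R)-5-[(tert-butyldiphenylsilyl)oxy]-1-(hydroxymethyl)cyclohexa-1(6),2-dien-4-ol
Conditions: i-Bu2AlH (3.5 equiv), CH2Cl2, −78 °C; aq. potassium sodium tartrate
Reagents that add atoms: none
Why: 1,2-Reduction of the dienoate by i-Bu2AlH at low temperature should give the primary allylic alcohol, the free O4–H only consuming one equivalent of hydride and the silyl ether being inert.

Step 6
Reactants: 9 diene diol; 10 benzoyl chloride
Product: 11 [(4R,5R)-5-[(tert-butyldiphenylsilyl)oxy]-4-hydroxycyclohexa-1(6),2-dien-1-yl]methyl benzoate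
Conditions: BzCl (1.05 equiv), pyridine, CH2Cl2, −40 → 0 °C
Reagents that add atoms: benzoyl chloride O=C(Cl)c1ccccc1
Why: Acylation with an acid chloride in pyridine at low temperature should select the primary allylic hydroxyl over the secondary O4–H, which is flanked by the bulky silyl ether.

Step 7
Reactants: 11 O7 benzoate; 12 di-tert-butyl dicarbonate
Product: 13 [(4R,5R)-4-[(tert-butoxycarbonyl)oxy]-5-[(tert-butyldiphenylsilyl)oxy]cyclohexa-1(6),2-dien-1-yl]methyl benzoate
Conditions: Boc2O, DMAP (0.2 equiv), MeCN, rt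
Reagents that add atoms: di-tert-butyl dicarbonate CC(C)(C)OC(=O)OC(=O)OC(C)(C)C
Why: DMAP-catalysed carbonate formation with Boc2O should acylate the one remaining hydroxyl and so install on O4 the carbonyl oxygen that will later bond to C3.

Step 8
Reactants: 13 silyl ether carbonate
Product: 14 [(4R,5R)-4-[(tert-butoxycarbonyl)oxy]-5-hydroxycyclohexa-1(6),2-dien-1-yl]methyl benzoate
Conditions: Bu4NF, AcOH (1:1), THF, 0 °C → rt
Reagents that add atoms: none
Why: Fluoride-induced cleavage of the silyl ether should free O5–H, the acetic acid buffer keeping the alkoxide protonated so that the neighbouring carbonate does not migrate and the benzoate is not cleaved.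

Step 9
Reactants: 14 dienol
Product: 15 [(1S,4R,5S,6S)-4-[(tert-butoxycarbonyl)oxy]-5-hydroxy-7-oxabicyclo[4.1.0]hept-2-en-1-yl]methyl benzoate
Conditions: mCPBA (1.1 equiv), CH2Cl2, 0 °C, NaHCO3 buffer
Reagents that add atoms: 3-chloroperoxybenzoic acid O=C(OO)c1cccc(Cl)c1
Why: Hydroxyl-directed peracid epoxidation (Henbest effect) should deliver oxygen to the trisubstituted, more electron-rich C1=C6 alkene on the face of the hydrogen-bonding O5–H, which sets C1 and C6 with the oxirane cis to O5, while the C2=C3 alkene, deactivated by the allylic carbonate and lacking a directing group, should stay intact.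

Step 10
Reactants: 15 epoxy alcohol; 10 benzoyl chloride
Product: 16 [(1S,4R,5S,6S)-5-(benzoyloxy)-4-[(tert-butoxycarbonyl)oxy]-7-oxabicyclo[4.1.0]hept-2-en-1-yl]methyl benzoate
Conditions: BzCl, pyridine, DMAP (cat.), CH2Cl2, 0 °C
Reagents that add atoms: benzoyl chloride O=C(Cl)c1ccccc1
Why: Pyridine-mediated benzoylation of the remaining secondary hydroxyl is a plain esterification under basic conditions that the vinyl oxirane and the carbonate should tolerate, and it completes the substrate of the key step.

Step 11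
Reactants: 16 epoxy dibenzoate carbonate
Product: 18 [(3R,4R,5R,6R)-5-(benzoyloxy)-3,4-(carbonyldioxy)-6-hydroxycyclohex-1-en-1-yl]methyl benzoate (3,4-cyclic carbonate of the target), via dioxolanylium zwitterion 17 (not isolated)
Conditions: BF3·OEt2 (0.2 equiv), CH2Cl2, −78 → −30 °C; aq. NaHCO3
Reagents that add atoms: none
Why: BF3 coordination weakens the tertiary, allylic C1–O bond of the oxirane, and the carbonyl oxygen of the O4 carbonate adds to C3 of the developing C1–C2–C3 allyl cation anti to the departing oxygen while the alkene shifts to C1=C2, giving zwitterion 17, which loses 2-methylpropene and passes its proton to O6 so that BF3 turns over. The closest known reaction type is the Lewis-acid-promoted opening of epoxides and capture of allylic cations by neighbouring tert-butyl carbonates, run here in the SN2' (1,4) sense on a diene monoepoxide. The dioxolanone ring closes in a 5-exo-trig mode, the migrating C2=C3 π bond lying outside the new ring. The new stereocentre C3 is fixed by the tether, since the carbonyl oxygen can reach C3 only from the face of O4 and O3 therefore arrives cis to O4, while C6 keeps the configuration of step 9 because its C–O bond is never broken. The step needs attack at C3 instead of C1 and carbonate participation ahead of the benzoates: closure at C1 would demand a seven-membered ring, the O5 benzoate sits syn to the leaving oxygen, and addition of the C7 benzoate at C1 is reversible whereas loss of 2-methylpropene makes the carbonate pathway irreversible.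

Step 12
Reactants: 18 cyclic carbonate
Product: 19 [(3R,4R,5R,6R)-5-(benzoyloxy)-3,4,6-trihydroxycyclohex-1-en-1-yl]methyl benzoate (CNP0198957.3)
Conditions: K2CO3 (0.2 equiv), MeOH, −20 → 0 °C; AcOH quench
Reagents that add atoms: none
Why: Base-catalysed transesterification with methanol should open the strained five-membered carbonate, a far better electrophile than the two aryl esters, and release it as dimethyl carbonate, so that a short, cold exposure frees O3–H and O4–H without changing any stereocentre.

**Compound list**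
1 | (−)-shikimic acid, (3R,4S,5R)-3,4,5-trihydroxycyclohex-1-ene-1-carboxylic acid | O=C(O)C1=C[C@@H](O)[C@@H](O)[C@H](O)C1 | starting material
2 | methyl shikimate (not isolated) | COC(=O)C1=C[C@@H](O)[C@@H](O)[C@H](O)C1 | intermediate
3 | methyl (3R,4S,5R)-5-hydroxy-3,4-(isopropylidenedioxy)cyclohex-1-ene-1-carboxylate | COC(=O)C1=C[C@H]2OC(C)(C)O[C@H]2[C@H](O)C1 | intermediate
4 | methyl (3R,4R,5R)-5-[(tert-butyldiphenylsilyl)oxy]-3,4-(isopropylidenedioxy)cyclohex-1-ene-1-carboxylate | COC(=O)C1=C[C@H]2OC(C)(C)O[C@H]2[C@H](O[Si](c2ccccc2)(c2ccccc2)C(C)(C)C)C1 | intermediate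
5 | methyl (3R,4R,5R)-5-[(tert-butyldiphenylsilyl)oxy]-3,4-dihydroxycyclohex-1-ene-1-carboxylate | COC(=O)C1=C[C@@H](O)[C@@H](O)[C@H](O[Si](c2ccccc2)(c2ccccc2)C(C)(C)C)C1 | intermediate
6 | O3 (2,4-dinitrophenyl)sulfenate ester of 5, C3–C5 unchanged (not isolated) | COC(=O)C1=C[C@@H](OSc2ccc(cc2[N+](=O)[O-])[N+](=O)[O-])[C@@H](O)[C@H](O[Si](c2ccccc2)(c2ccccc2)C(C)(C)C)C1 | intermediate
7 | methyl 1-[(2,4-dinitrophenyl)sulfinyl]-4-hydroxy-5-[(tert-butyldiphenylsilyl)oxy]cyclohex-2-ene-1-carboxylate, sulfur on the face of C1 cis to O4, C4 and C5 unchanged (not isolated) | COC(=O)[C@]1(S(=O)c2ccc(cc2[N+](=O)[O-])[N+](=O)[O-])C=C[C@@H](O)[C@H](O[Si](c2ccccc2)(c2ccccc2)C(C)(C)C)C1 | intermediate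
8 | methyl (4R,5R)-5-[(tert-butyldiphenylsilyl)oxy]-4-hydroxycyclohexa-1(6),2-diene-1-carboxylate | COC(=O)C1=C[C@@H](O[Si](c2ccccc2)(c2ccccc2)C(C)(C)C)[C@H](O)C=C1 | intermediate
9 | (4R,5R)-5-[(tert-butyldiphenylsilyl)oxy]-1-(hydroxymethyl)cyclohexa-1(6),2-dien-4-ol | OCC1=C[C@@H](O[Si](c2ccccc2)(c2ccccc2)C(C)(C)C)[C@H](O)C=C1 | intermediate
10 | benzoyl chloride | O=C(Cl)c1ccccc1 | starting material
11 | [(4R,5R)-5-[(tert-butyldiphenylsilyl)oxy]-4-hydroxycyclohexa-1(6),2-dien-1-yl]methyl benzoate | O=C(OCC1=C[C@@H](O[Si](c2ccccc2)(c2ccccc2)C(C)(C)C)[C@H](O)C=C1)c1ccccc1 | intermediate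
12 | di-tert-butyl dicarbonate | CC(C)(C)OC(=O)OC(=O)OC(C)(C)C | starting material
13 | [(4R,5R)-4-[(tert-butoxycarbonyl)oxy]-5-[(tert-butyldiphenylsilyl)oxy]cyclohexa-1(6),2-dien-1-yl]methyl benzoate | O=C(OCC1=C[C@@H](O[Si](c2ccccc2)(c2ccccc2)C(C)(C)C)[C@H](OC(=O)OC(C)(C)C)C=C1)c1ccccc1 | intermediate
14 | [(4R,5R)-4-[(tert-butoxycarbonyl)oxy]-5-hydroxycyclohexa-1(6),2-dien-1-yl]methyl benzoate | O=C(OCC1=C[C@@H](O)[C@H](OC(=O)OC(C)(C)C)C=C1)c1ccccc1 | intermediate
15 | [(1S,4R,5S,6S)-4-[(tert-butoxycarbonyl)oxy]-5-hydroxy-7-oxabicyclo[4.1.0]hept-2-en-1-yl]methyl benzoate | O=C(OC[C@@]12C=C[C@@H](OC(=O)OC(C)(C)C)[C@H](O)[C@@H]1O2)c1ccccc1 | intermediate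
16 | [(1S,4R,5S,6S)-5-(benzoyloxy)-4-[(tert-butoxycarbonyl)oxy]-7-oxabicyclo[4.1.0]hept-2-en-1-yl]methyl benzoate | O=C(OC[C@@]12C=C[C@@H](OC(=O)OC(C)(C)C)[C@H](OC(=O)c3ccccc3)[C@@H]1O2)c1ccccc1 | intermediate
17 | 2-tert-butoxy-1,3-dioxolan-2-ylium ion cis-fused at C3/C4, O6 bound to BF3 (not isolated) | O=C(OCC1=C[C@H]2O[C+](OC(C)(C)C)O[C@H]2[C@H](OC(=O)c2ccccc2)[C@@H]1O[B-](F)(F)F)c1ccccc1 | intermediate
18 | [(3R,4R,5R,6R)-5-(benzoyloxy)-3,4-(carbonyldioxy)-6-hydroxycyclohex-1-en-1-yl]methyl benzoate | O=C(OCC1=C[C@H]2OC(=O)O[C@H]2[C@H](OC(=O)c2ccccc2)[C@@H]1O)c1ccccc1 | intermediate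
19 | [(3R,4R,5R,6R)-5-(benzoyloxy)-3,4,6-trihydroxycyclohex-1-en-1-yl]methyl benzoate | O=C(OCC1=C[C@@H](O)[C@@H](O)[C@H](OC(=O)c2ccccc2)[C@@H]1O)c1ccccc1 | target

Total step count: 12. Longest linear sequence: 12 steps (1 to 19).

**Steps most likely to fail**

Step 4. The sulfenyl chloride may not discriminate O3–H from O4–H, or the sulfenate-to-sulfoxide shift may stall because the alkene has to leave conjugation with the ester, so that sulfenate cleavage outruns diene formation. The fallback sets out from 5 and returns at 8. Diol 5 is treated with MeC(OMe)3 and CSA, and the cyclic orthoester is opened with aqueous AcOH, which should place the acetyl group on the pseudoaxial allylic oxygen and give the 3-O-acetate F1. TESOTf and 2,6-lutidine at −78 °C cap O4 to give the acetate silyl ether F2. Pd(PPh3)4 with Et3N in dioxane at 80 °C then effects a Tsuji–Trost-type elimination: zerovalent palladium ionises the allylic acetate from the face of O5, and the only hydrogen anti to the metal beside the allyl unit is on C6, so the bis-silyl diene ester F3 should result. AcOH–THF–H2O removes the triethylsilyl group and gives 8.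

Step 11. After ionisation of the oxirane, a hydride shift to a ketone (Meinwald-type), capture at C1 by the C7 benzoate, or loss of the tert-butyl group before the C3–O bond forms may win. The fallback sets out from 11 and returns at 18. Alcohol 11 is converted with 1,1'-carbonyldiimidazole and then Me2NH into the O4 dimethylcarbamate F4. Bu4NF/AcOH gives the carbamate dienol F5, mCPBA with NaHCO3 buffer gives the cis epoxy alcohol F6, and BzCl/pyridine gives the epoxy dibenzoate carbamate F7. BF3·OEt2 (1.1 equiv) at −78 °C should then close the same C3–O bond through the more electron-rich carbamate carbonyl oxygen, which cannot fragment before the bond is made, to give the cyclic iminium zwitterion F8. Aqueous NaHCO3 hydrolyses this to 18.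

Step 12. Under the basic methanolysis the O5 benzoyl group may shift to the neighbouring hydroxyls, above all to the cis O6–H, or a benzoate may be methanolysed. The fallback sets out from 18 and returns at 19. O6–H of 18 is silylated with TESOTf and 2,6-lutidine at −78 °C to give the silyl ether carbonate F9, which closes the cis-vicinal migration channel. K2CO3 in MeOH then removes the carbonate to give the silyl ether diol F10. HF·pyridine in THF/pyridine at 0 °C frees O6 under acidic conditions, in which benzoates do not migrate, and gives 19.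

**Further compounds**
F1 | step 4 | 3-O-acetate of 5 | COC(=O)C1=C[C@@H](OC(C)=O)[C@@H](O)[C@H](O[Si](c2ccccc2)(c2ccccc2)C(C)(C)C)C1
F2 | step 4 | 3-O-acetyl-4-O-triethylsilyl derivative of 5 | COC(=O)C1=C[C@@H](OC(C)=O)[C@@H](O[Si](CC)(CC)CC)[C@H](O[Si](c2ccccc2)(c2ccccc2)C(C)(C)C)C1
F3 | step 4 | 4-O-triethylsilyl ether of 8 | COC(=O)C1=C[C@@H](O[Si](c2ccccc2)(c2ccccc2)C(C)(C)C)[C@H](O[Si](CC)(CC)CC)C=C1
F4 | step 11 | O4 N,N-dimethylcarbamate of 11 | O=C(OCC1=C[C@@H](O[Si](c2ccccc2)(c2ccccc2)C(C)(C)C)[C@H](OC(=O)N(C)C)C=C1)c1ccccc1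
F5 | step 11 | O4 N,N-dimethylcarbamate analogue of 14 | O=C(OCC1=C[C@@H](O)[C@H](OC(=O)N(C)C)C=C1)c1ccccc1
F6 | step 11 | O4 N,N-dimethylcarbamate analogue of 15 | O=C(OC[C@@]12C=C[C@@H](OC(=O)N(C)C)[C@H](O)[C@@H]1O2)c1ccccc1
F7 | step 11 | O4 N,N-dimethylcarbamate analogue of 16 | O=C(OC[C@@]12C=C[C@@H](OC(=O)N(C)C)[C@H](OC(=O)c3ccccc3)[C@@H]1O2)c1ccccc1
F8 | step 11 | 2-(dimethyliminio)-1,3-dioxolane cis-fused at C3/C4, O6 bound to BF3 | O=C(OCC1=C[C@H]2OC(=[N+](C)C)O[C@H]2[C@H](OC(=O)c2ccccc2)[C@@H]1O[B-](F)(F)F)c1ccccc1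
F9 | step 12 | 6-O-triethylsilyl ether of 18 | O=C(OCC1=C[C@H]2OC(=O)O[C@H]2[C@H](OC(=O)c2ccccc2)[C@@H]1O[Si](CC)(CC)CC)c1ccccc1
F10 | step 12 | 6-O-triethylsilyl ether of 19 | O=C(OCC1=C[C@@H](O)[C@@H](O)[C@H](OC(=O)c2ccccc2)[C@@H]1O[Si](CC)(CC)CC)c1ccccc1
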